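**Retrosynthetic overview**
- Cut the aryl–CH2 bond of the methylene bridge: arzanol ⇒ 3-prenylphloroacetophenone (nucleophile at its only free ring CH) + 6-ethyl-5-methyl-3-methylene-pyran-2,4-dione (electrophile).
- The methylene-dione is released from a latent form, a C3-aminoxylated 3-methylpyrone, so the bridge carbon starts as the 3-CH3 of 6-ethyl-4-hydroxy-3,5-dimethyl-2-pyrone (proposed new step).
- The pyrone ring is the only ring built: DBU lactonisation of a 3,5-dioxoheptanoate made by β-keto ester dianion acylation with a Weinreb amide.
- The prenylarene comes from direct C-prenylation of commercial phloroacetophenone; the benzene ring is bought intact.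
- Order: pyrone ring first (step 2), fragment union last (step 5).

Assumption: the target SMILES has no stereocentres and no stereogenic double bond (the prenyl terminus carries two methyls), so arzanol is achiral and "single enantiomer" needs no stereocontrol.

**Step 1**
Reactants: 1, ethyl 2-methyl-3-oxopentanoate (racemic); 2, N-methoxy-N-methylpropanamide
Product: 3, ethyl 2,4-dimethyl-3,5-dioxoheptanoate (mixture of diastereomers and keto/enol tautomers)
Conditions: NaH (1.1 eq), THF, 0 °C; n-BuLi (1.05 eq), 0 °C; then 2 (1.0 eq), 0 °C → rt; aq. NH4Cl / 1 M HCl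
Reagents that add atoms: N-methoxy-N-methylpropanamide (2), CCC(=O)N(C)OC (delivers the propanoyl group)
Why: γ-Acylation of a β-keto ester dianion (Huckin–Weiler type) with a Weinreb amide, whose chelated tetrahedral intermediate prevents over-addition; the two epimerisable CH(Me) centres are lost in step 2.

**Step 2**
Reactants: 3, ethyl 2,4-dimethyl-3,5-dioxoheptanoate
Product: 4, 6-ethyl-4-hydroxy-3,5-dimethyl-2H-pyran-2-one
Conditions: DBU (1.5 eq), PhMe, reflux, 3 h; 1 M HCl workup
Reagents that add atoms: none
Why: Base-mediated enol-lactonisation of a 3,5-dioxo ester (C5 enolate oxygen attacks the ester, loss of EtOH), driven by formation of the acidic, conjugated 4-hydroxy-2-pyrone.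

**Step 3**
Reactants: 4, 6-ethyl-4-hydroxy-3,5-dimethyl-2H-pyran-2-one; 5, 4-acetamido-2,2,6,6-tetramethyl-1-oxopiperidinium tetrafluoroborate (Bobbitt's salt)
Product: 6, (±)-3-[(4-acetamido-2,2,6,6-tetramethylpiperidin-1-yl)oxy]-6-ethyl-3,5-dimethyl-2H-pyran-2,4(3H)-dione (racemic at C3; this centre is destroyed in step 5)
Conditions: 5 (1.05 eq), NaHCO3 (2 eq), MeCN, −20 → 0 °C, dark; cold aqueous workup; use at once or store ≤ −20 °C
Reagents that add atoms: Bobbitt's salt (5), CC(=O)NC1CC(C)(C)[N+](=O)C(C)(C)C1.F[B-](F)(F)F (delivers the aminoxyl group)
Why: α-Oxyamination of a 1,3-dicarbonyl enol(ate) by attack of C3, the only doubly activated carbon, on the electrophilic oxygen of the oxoammonium ion; C3 is quaternary, so no Kornblum-type elimination to a carbonyl is possible.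

**Step 4**
Reactants: 7, 1-(2,4,6-trihydroxyphenyl)ethanone (phloroacetophenone, dried); 8, 1-bromo-3-methylbut-2-ene (prenyl bromide)
Product: 9, 1-[2,4,6-trihydroxy-3-(3-methylbut-2-en-1-yl)phenyl]ethanone
Conditions: 8 (0.9 eq), DBU (1.0 eq), THF, 0 °C → rt, 16 h; 1 M HCl; chromatography with recovery of 7
Reagents that add atoms: prenyl bromide (8), CC(C)=CCBr
Why: Direct C-alkylation (SN2) of the ambident phloroglucinolate by a soft allylic bromide followed by re-aromatisation; the two free ring positions are equivalent, and sub-stoichiometric bromide limits bis- and O-prenylation (expect a modest yield).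

**Step 5**
Reactants: 6, the C3-aminoxylated pyrandione (1.3 eq); 9, 3-prenylphloroacetophenone (1.0 eq)
Product: 10, arzanol, 3-{[3-acetyl-2,4,6-trihydroxy-5-(3-methylbut-2-en-1-yl)phenyl]methyl}-6-ethyl-4-hydroxy-5-methyl-2H-pyran-2-one
Conditions: degassed MeCN (0.2 M in 9), 55–60 °C, Ar, dark, 6–12 h; dilute citric acid wash to remove 4-acetamido-2,2,6,6-tetramethylpiperidin-1-ol; chromatography
Reagents that add atoms: none beyond reactants 6 and 9
Why: Proposed new method: thermally triggered alkoxyamine unmasking with in situ arene capture, a formal C(sp3)–H/C(sp2)–H cross-dehydrogenative methylene bridging. The C3–ON bond of 6 lies between a ketone and a lactone carbonyl and should homolyse reversibly at about 50–60 °C; the nitroxide then abstracts a β-hydrogen from the only site available, the 3-CH3 (disproportionation), releasing 6-ethyl-5-methyl-3-methylene-2H-pyran-2,4(3H)-dione and a non-oxidising hydroxylamine; the single free, enol-like ring CH of 9 adds in a Friedel–Crafts-type Michael addition and both rings re-enolise to give 10. Cross-selectivity is built in, because the C1 unit sits only on the pyrone, no C3–H pyrone is present to give bis-pyrone, and 9 has one free position; slow release keeps the acceptor concentration low, and no acid is present to cyclise the prenyl group to a chroman. The closest known reaction types are TEMPO-mediated oxidative conversion of 2-methyl cyclic β-triketones into alkylidene triketones, disproportionation of α-methyl carbonyl alkoxyamines to alkene plus hydroxylamine, and Mannich-base generation of the same kind of methylene-dione for alkylation of acylphloroglucinols.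

**Compound list**
1 | ethyl 2-methyl-3-oxopentanoate | CCOC(=O)C(C)C(=O)CC | starting material
2 | N-methoxy-N-methylpropanamide | CCC(=O)N(C)OC | starting material
3 | ethyl 2,4-dimethyl-3,5-dioxoheptanoate | CCOC(=O)C(C)C(=O)C(C)C(=O)CC | intermediate
4 | 6-ethyl-4-hydroxy-3,5-dimethyl-2H-pyran-2-one | CCc1oc(=O)c(C)c(O)c1C | intermediate
5 | 4-acetamido-2,2,6,6-tetramethyl-1-oxopiperidinium tetrafluoroborate | CC(=O)NC1CC(C)(C)[N+](=O)C(C)(C)C1.F[B-](F)(F)F | starting material
6 | (±)-3-[(4-acetamido-2,2,6,6-tetramethylpiperidin-1-yl)oxy]-6-ethyl-3,5-dimethyl-2H-pyran-2,4(3H)-dione | CCC1=C(C)C(=O)C(C)(ON2C(C)(C)CC(NC(C)=O)CC2(C)C)C(=O)O1 | intermediate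
7 | 1-(2,4,6-trihydroxyphenyl)ethanone | CC(=O)c1c(O)cc(O)cc1O | starting material
8 | 1-bromo-3-methylbut-2-ene | CC(C)=CCBr | starting material
9 | 1-[2,4,6-trihydroxy-3-(3-methylbut-2-en-1-yl)phenyl]ethanone | CC(=O)c1c(O)cc(O)c(CC=C(C)C)c1O | intermediate
10 | arzanol | CCc1oc(=O)c(Cc2c(O)c(CC=C(C)C)c(O)c(C(C)=O)c2O)c(O)c1C | target

**Totals**
Total steps: 5. Longest linear sequence: 4 steps (1 → 3 → 4 → 6 → 10); the arene branch is 1 step.

**Three steps most likely to fail, with fallbacks**
1. Step 5 (proposed new step). Risks are radical side reactions of the C3 radical with the phenol or prenyl group, or dimerisation of the methylene-dione. Fallback (known chemistry): make the C3-unsubstituted pyrone, 6-ethyl-4-hydroxy-5-methyl-2H-pyran-2-one, by the same steps 1–2 from ethyl 3-oxopentanoate (CCC(=O)CC(=O)OCC). Treat it with Eschenmoser's salt (dimethylmethyleneammonium iodide) to form the Mannich base and methylene-dione in situ, and trap with 9; here the bridge carbon comes from a formaldehyde equivalent instead of a C–H oxidation.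
2. Step 3 (alkoxyamine formation and stability). Compound 6 may lose hydroxylamine below room temperature or be hard to isolate. Fallback: install a phenylselanyl group at C3 of 4 (PhSeCl, pyridine) and unmask the same methylene-dione by selenoxide syn-elimination (H2O2, ≤ 0 °C), the classical route to 2-methylene-1,3-dicarbonyls. Quench the oxidant and let the methylene-dione rest as its thermally reversible hetero-Diels–Alder dimer, then add 9 and warm.
3. Step 4 (mono-C-prenylation). O-alkylation, bis-prenylation and chroman formation erode the yield. Fallback: O-alkylation followed by aromatic Claisen rearrangement. Form the 4-O-(1,1-dimethylprop-2-ynyl) ether of 7 (3-chloro-3-methylbut-1-yne, K2CO3, KI), semi-hydrogenate with Lindlar catalyst to the 1,1-dimethylallyl ether, and heat for the [3,3] shift. This delivers exactly one prenyl group, with allyl inversion, to the equivalent ortho carbon and gives 9.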